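A process chemist with maple and elm on the bench wants to know which of starting material or product stands highest when the time is up, and how much of it.

the same everywhere: starting material 0.30 M; protic impurity 0.150 M; free catalyst 0.66 mM; time 40 s
- maple: reagent 0.360 M
- elm: reagent 0.540 M

    reagent + free catalyst → spent catalyst (k1 = 0.33 M⁻¹ s⁻¹)
    starting material + protic impurity → quenched substrate (k2 = 0.88 M⁻¹ s⁻¹)
    starting material + reagent + free catalyst ⇌ product + free catalyst, rate k3*[starting material]*[reagent]*[free catalyst] forward; the back reaction follows from the equilibrium constant (K3 = 1.9 M⁻¹, k3 = 690 M⁻² s⁻¹)

* which of these there is most of at the end, counted by the starting material in it, maple (starting material / product)
* which of these there is most of at the end, counted by the starting material in it, elm (starting material / product)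
* amount of the one of these that there is most of at the end, in percent of the starting material charged, maple
* amount of the one of these that there is most of at the end, in percent of the starting material charged, elm

1. Take the bench rule from the catalysed step and divide its forward rate by its back rate. Free catalyst and the rate constant cancel and time drops out, so at balance (thermodynamic control) product over starting material equals the equilibrium constant times the free reagent concentration. With reagent as charged, that gives 0.684 in maple. Call this Q, the equilibrium constant times the reagent concentration. Elm has 1.03. Reagent is used as the flask runs, so both are figures from the charge.

2. At balance, product leads where Q stands above 1. From the charge you guess starting material in maple and, very narrowly, product in elm.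

3. The rule stops working where the catalyst is lost before balance comes. Divide the forward rate per starting material by the loss rate per catalyst, and reagent cancels as well. Over the catalyst's whole life, the forward step gets 1.99 half-lives, from the rate constant 690 M⁻² s⁻¹, the catalyst charge 0.66 mM and the loss constant 0.33 M⁻¹ s⁻¹. That is few, so balance is not assured, and Q gives the side as a guess and the amounts roughly.

4. My own reckoning: the quench half-life of 5.3 s is short against 40 s, so count the protic impurity as taking 50.0% of the starting material. Q then shares out the rest. Maple keeps 29.7% as starting material. Elm is a near tie, with 25.3% product against 24.7% starting material.

5. The forecast says starting material at 30% in maple and product at 28% in elm, since “the extra reagent pushes the equilibrium further over”. It names the same leaders as I do, but its elm figure is higher than mine.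

6. The flasks give starting material at 30.3% in maple and product at 28.9% in elm. The extra reagent may be called the main reason elm's product stands above maple's: with maple's reagent, elm's 28.9% becomes 20.7%. Product over starting material ends at 0.683 in maple, above the 0.565 that Q gives with the reagent still free at the end. In elm it ends at 1.27, above a Q of 0.860 reckoned the same way, so product leads there with Q below 1. Elm with 0.14 M of reagent still has 23.0% of its free catalyst at the end, has a Q of 0.214 from its free reagent, and ends with 9.03% product against 41.3% starting material, a ratio of 0.219.

(Its constants are made up; the result is computed.)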